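## Retrosynthetic overview

1. The pyranone ring is made last: Stille coupling/lactonisation of a (Z)-β-iodoenone, which comes from an ynone whose propargylic carbinol is installed early by aldol at C6 of carvone.
2. The spiro-glycidate comes from a ketone-relayed nucleophilic epoxidation of a γ-keto enoate (CO2Me cis to C2), obtained by opening and oxidising an α,β-unsaturated δ-lactone.
3. Key disconnection: the C1=Cα bond and the δ-lactone ring are formed by a cathodic reductive olefinating lactonisation of a β-(dichloroacetoxy) ketone.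
4. The C2 quaternary centre and the C5 carbinol come from one L-Selectride double reduction/aldol with furan-3-carbaldehyde; the C6 quaternary centre comes from methylation then aldol of (S)-carvone.
5. Ring order: cyclohexane (bought with carvone) → temporary δ-lactone → epoxide → pyranone.

Conventions: ring carbons are numbered as in carvone (C1 = carbonyl, later spiro carbon; C2 = methyl-bearing carbon; C5 = carbon with the chiral-pool substituent; C6 = second quaternary carbon); "upper face" is the face of the C5 substituent.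
Assumption: 3, 8 and 22 are bought; the two temporary carbinol centres (furyl carbinol and propargylic carbinol) are carried as epimer mixtures and drawn without configuration, because both are later oxidised to ketones.

## Route

Step 1
Reactants: 1 (S)-(+)-carvone
Product: 2 trans-6-methylcarvone (6-methyl anti to the isopropenyl group; minor 6-epimer carried along)
Conditions: LDA (1.05 equiv), THF, −78 °C; MeI, −78 → −20 °C
Reagents that add atoms: iodomethane CI
Why: Kinetic α′-deprotonation gives the cross-conjugated lithium enolate, which is C-methylated (enolate alkylation); the C6 configuration is irrelevant because C6 is re-enolised in step 3.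

Step 2
Reactants: 3 2-methyl-2-(trimethylsilyloxy)but-3-yne
Product: 4 4-methyl-4-(trimethylsilyloxy)pent-2-ynal
Conditions: n-BuLi, THF, −78 °C; DMF; pH 6 aqueous quench
Reagents that add atoms: N,N-dimethylformamide CN(C)C=O
Why: Formylation of a lithium acetylide with DMF; no stereocentre is involved.

Step 3
Reactants: 2 trans-6-methylcarvone; 4 4-methyl-4-(trimethylsilyloxy)pent-2-ynal
Product: 6 enone with quaternary C6 carrying methyl (cis to isopropenyl) and the CH(OTES)–C≡C–CMe2OTMS chain (trans to isopropenyl; carbinol epimers), via lithium aldolate 5 (not isolated)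
Conditions: LDA (1.1 equiv), THF, −78 → −20 °C; 4, −78 °C; TESOTf (1.2 equiv), −78 °C
Reagents that add atoms: triethylsilyl trifluoromethanesulfonate CC[Si](CC)(CC)OS(=O)(=O)C(F)(F)F
Why: Aldol addition of the tetrasubstituted α′-enolate to the ynal occurs anti to the adjacent C5 isopropenyl group, so the carvone stereocentre sets the C6 quaternary centre; silylating the aldolate at −78 °C blocks retro-aldol.

Step 4
Reactants: 6 C6-aldol TES ether
Product: 7 5-acetyl enone (isopropenyl cleaved to acetyl; otherwise as 6)
Conditions: OsO4 (2 mol %), NaIO4 (4 equiv), 2,6-lutidine (2 equiv), dioxane/H2O 3:1, 20 °C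
Reagents that add atoms: osmium tetroxide O=[Os](=O)(=O)=O (catalytic oxygen carrier); sodium periodate [Na+].[O-]I(=O)(=O)=O
Why: Lemieux–Johnson cleavage: the electron-rich 1,1-disubstituted alkene reacts far faster than the enone or the alkyne, and the buffered neutral medium leaves C5 (now α to a ketone) unepimerised.

Step 5
Reactants: 7 5-acetyl enone; 8 furan-3-carbaldehyde
Product: 11 C1 ketone with quaternary C2 (methyl down; CH(OCOCHCl2)(3-furyl) up) and C5 (R)-configured CH(CH3)OCOCHCl2 (furyl carbinol epimers), via dilithium enolate alkoxide 9 (not isolated), via dilithium aldolate 10 (not isolated)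
Conditions: L-Selectride (2.3 equiv), THF, −78 °C; 8 (1.3 equiv), −78 °C; Cl2CHCOCl (3 equiv), −78 → 0 °C
Reagents that add atoms: dichloroacetyl chloride ClC(Cl)C(Cl)=O
Why: L-Selectride reduces the methyl ketone (Felkin–Anh, hydride anti to the quaternary C6, giving the required carbinol) and the enone (conjugate reduction); the tetrasubstituted enolate then adds to 8 (aldol) on the face opposite the pseudo-axial C6 side chain, setting the C2 quaternary centre, and in situ O-acylation of both alkoxides stops retro-aldol.

Step 6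
Reactants: 11 bis(dichloroacetate) ketone
Product: 13 α,β-unsaturated δ-lactone fused at C1–C2 (C1=CH–C(=O)–O–CH(3-furyl)–C2; C5 carbinol now as acetate), via zinc chlorohydrin alkoxide 12 (not isolated)
Conditions: undivided cell, Zn anode, RVC cathode, n-Bu4NBr (0.1 M), DMF, 20 °C, constant current 4 mA cm⁻², 9 F mol⁻¹; aqueous NH4Cl work-up
Reagents that add atoms: none
Why: Proposed new method: cathodic reductive olefinating lactonisation — 2e⁻ cleavage of one C–Cl bond of the furyl-carbinol dichloroacetate gives a zinc α-chloro enolate (Zn²⁺ from the anode) that adds 6-exo to the adjacent doubly neopentyl C1 ketone, and 2e⁻ cleavage of the second C–Cl bond in the β-zinc-alkoxy chloro lactone triggers E1cB loss of zinc oxide, giving the conjugated lactone with the ester carbon necessarily cis to C2 without base and hence without retro-aldol (the C5 dichloroacetate cannot reach C1 except through a bridged seven-membered ring and ends as the acetate); the closest known reactions are sacrificial-anode electro-Reformatsky additions and Cr(II)- or Sm(II)-mediated aldol/β-elimination olefinations with dichloroacetates.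

Step 7
Reactants: 13 α,β-unsaturated δ-lactone
Product: 15 open methyl enoate with CO2Me cis to C2 and free furyl carbinol/C5 carbinol/tertiary alcohol (propargylic OTES kept), via lithium carboxylate 14 (not isolated)
Conditions: LiOH·H2O (6 equiv), THF/MeOH/H2O 3:1:1, 40 °C; evaporate; MeI (3 equiv), DMF, 0 → 20 °C; used crude
Reagents that add atoms: lithium hydroxide [Li+].[OH-]; iodomethane CI
Why: Saponification of the lactone, the acetate and the tertiary TMS ether followed by SN2 O-methylation of the carboxylate; the alkene geometry is inherited from the ring, and the crude ester is oxidised at once so it cannot relactonise.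

Step 8
Reactants: 15 hydroxy enoate
Product: 16 γ-keto enoate (3-furoyl on C2; CO2Me cis to C2)
Conditions: activated MnO2 (30 equiv), CH2Cl2, 20 °C
Reagents that add atoms: none
Why: MnO2 oxidises only the activated (3-furyl, benzylic-type) carbinol, so the saturated C5 carbinol and the tertiary alcohol survive and both furyl-carbinol epimers converge on one ketone.

Step 9
Reactants: 16 γ-keto enoate
Product: 18 spiro-glycidic methyl ester (epoxide oxygen on the face of the furoyl group; CO2Me cis to C2; propargylic OTES kept), via dioxolane ester enolate 17 (not isolated)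
Conditions: 30% aq. H2O2 (5 equiv), LiOH·H2O (1.2 equiv), THF/MeOH 3:1, 0 °C
Reagents that add atoms: hydrogen peroxide OO
Why: Weitz–Scheffer nucleophilic epoxidation relayed by the neighbouring ketone: the peroxy-hemiketal at the furoyl carbonyl delivers oxygen to C1 by 5-exo peroxy-Michael addition, necessarily on the furoyl face, and the lithium ester enolate then displaces the hemiketal oxygen (3-exo-tet) with the ester held on the C2 side (starting geometry plus Li bridging to the departing oxygen), so the C2 centre sets both epoxide centres.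

Step 10
Reactants: 18 spiro-glycidate TES ether
Product: 19 propargylic alcohol (carbinol epimers)
Conditions: HF·pyridine, pyridine, THF, 0 → 20 °C
Reagents that add atoms: none
Why: Fluoride desilylation of the TES ether; the electron-poor glycidic ester and the acylfuran tolerate buffered HF·pyridine.

Step 11
Reactants: 19 propargylic alcohol
Product: 20 ynone (C6–C(=O)–C≡C–CMe2OH)
Conditions: activated MnO2 (20 equiv), CH2Cl2, 20 °C
Reagents that add atoms: none
Why: MnO2 oxidises the propargylic alcohol selectively (both epimers converge); the saturated secondary and the tertiary alcohols do not react.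

Step 12
Reactants: 20 ynone
Product: 21 (Z)-β-iodoenone (iodine on the carbon bearing CMe2OH and cis to the ketone)
Conditions: NaI (1.5 equiv), AcOH (3 equiv), acetone, 0 °C
Reagents that add atoms: sodium iodide [Na+].[I-]
Why: Conjugate anti-hydroiodination of the ynone puts iodine on the β-carbon cis to the carbonyl; brief, cold, near-stoichiometric conditions spare the hindered glycidic ester.

Step 13
Reactants: 21 (Z)-β-iodoenone; 22 ethyl (Z)-3-(tributylstannyl)acrylate
Product: 24 CNP0293135.1 (target), via hydroxy dienoate 23 (not isolated)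
Conditions: Pd2(dba)3 (5 mol %), AsPh3 (20 mol %), CuI (10 mol %), NMP, 25 °C; then PPTS (cat.), 40 °C
Reagents that add atoms: none
Why: Stille coupling with retention at both alkenes gives the cis-dienoate, whose tertiary alcohol lactonises onto the cis ester (transesterification) to close the 5-ylidene-pyran-2-one with the ketone cis to the ring vinyl group, as in the target.

## Compound list

1 | (S)-(+)-carvone | O=C1C(C)=CC[C@H](C(C)=C)C1 | starting material
2 | trans-6-methylcarvone (6-Me anti to isopropenyl, major epimer) | O=C1C(C)=CC[C@H](C(C)=C)[C@H]1C | intermediate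
3 | 2-methyl-2-(trimethylsilyloxy)but-3-yne | C#CC(C)(C)O[Si](C)(C)C | starting material
4 | 4-methyl-4-(trimethylsilyloxy)pent-2-ynal | O=CC#CC(C)(C)O[Si](C)(C)C | intermediate
5 | lithium aldolate of 2 and 4 (not isolated) | [Li+].O=C1C(C)=CC[C@H](C(C)=C)[C@@]1(C)C([O-])C#CC(C)(C)O[Si](C)(C)C | intermediate
6 | C6-aldol TES ether (chain anti to isopropenyl, carbinol epimers) | O=C1C(C)=CC[C@H](C(C)=C)[C@@]1(C)C(O[Si](CC)(CC)CC)C#CC(C)(C)O[Si](C)(C)C | intermediate
7 | 5-acetyl enone | O=C1C(C)=CC[C@H](C(C)=O)[C@@]1(C)C(O[Si](CC)(CC)CC)C#CC(C)(C)O[Si](C)(C)C | intermediate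
8 | furan-3-carbaldehyde | O=Cc1ccoc1 | starting material
9 | dilithium enolate alkoxide (not isolated) | [Li+].[Li+].[O-]C1=C(C)CC[C@H]([C@@H](C)[O-])[C@@]1(C)C(O[Si](CC)(CC)CC)C#CC(C)(C)O[Si](C)(C)C | intermediate
10 | dilithium aldolate (not isolated) | [Li+].[Li+].O=C1[C@](C)(C([O-])c2ccoc2)CC[C@H]([C@@H](C)[O-])[C@@]1(C)C(O[Si](CC)(CC)CC)C#CC(C)(C)O[Si](C)(C)C | intermediate
11 | bis(dichloroacetate) ketone (furyl carbinol epimers) | O=C1[C@](C)(C(OC(=O)C(Cl)Cl)c2ccoc2)CC[C@H]([C@@H](C)OC(=O)C(Cl)Cl)[C@@]1(C)C(O[Si](CC)(CC)CC)C#CC(C)(C)O[Si](C)(C)C | intermediate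
12 | zinc chlorohydrin alkoxide of the δ-lactone (not isolated; drawn as the free alcohol) | O=C1OC(c2ccoc2)[C@]3(C)CC[C@H]([C@@H](C)OC(=O)C(Cl)Cl)[C@@](C)(C(O[Si](CC)(CC)CC)C#CC(C)(C)O[Si](C)(C)C)C3(O)C1Cl | intermediate
13 | α,β-unsaturated δ-lactone, C5 carbinol acetate | O=C1OC(c2ccoc2)[C@]3(C)CC[C@H]([C@@H](C)OC(C)=O)[C@@](C)(C(O[Si](CC)(CC)CC)C#CC(C)(C)O[Si](C)(C)C)C3=C1 | intermediate
14 | lithium carboxylate of the opened lactone (not isolated) | [Li+].[O-]C(=O)/C=C1\[C@](C)(C(O)c2ccoc2)CC[C@H]([C@@H](C)O)[C@@]1(C)C(O[Si](CC)(CC)CC)C#CC(C)(C)O | intermediate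
15 | hydroxy enoate methyl ester (CO2Me cis to C2) | COC(=O)/C=C1\[C@](C)(C(O)c2ccoc2)CC[C@H]([C@@H](C)O)[C@@]1(C)C(O[Si](CC)(CC)CC)C#CC(C)(C)O | intermediate
16 | γ-keto enoate (3-furoyl on C2) | COC(=O)/C=C1\[C@](C)(C(=O)c2ccoc2)CC[C@H]([C@@H](C)O)[C@@]1(C)C(O[Si](CC)(CC)CC)C#CC(C)(C)O | intermediate
17 | 1,2-dioxolane ester enolate (not isolated; drawn as the neutral ester) | COC(=O)C[C@@]12OOC(O)(c3ccoc3)[C@]1(C)CC[C@H]([C@@H](C)O)[C@@]2(C)C(O[Si](CC)(CC)CC)C#CC(C)(C)O | intermediate
18 | spiro-glycidate, propargylic TES ether | COC(=O)[C@H]1O[C@@]12[C@](C)(C(=O)c1ccoc1)CC[C@H]([C@@H](C)O)[C@@]2(C)C(O[Si](CC)(CC)CC)C#CC(C)(C)O | intermediate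
19 | spiro-glycidate, propargylic alcohol | COC(=O)[C@H]1O[C@@]12[C@](C)(C(=O)c1ccoc1)CC[C@H]([C@@H](C)O)[C@@]2(C)C(O)C#CC(C)(C)O | intermediate
20 | ynone | COC(=O)[C@H]1O[C@@]12[C@](C)(C(=O)c1ccoc1)CC[C@H]([C@@H](C)O)[C@@]2(C)C(=O)C#CC(C)(C)O | intermediate
21 | (Z)-β-iodoenone | COC(=O)[C@H]1O[C@@]12[C@](C)(C(=O)c1ccoc1)CC[C@H]([C@@H](C)O)[C@@]2(C)C(=O)/C=C(\I)C(C)(C)O | intermediate
22 | ethyl (Z)-3-(tributylstannyl)acrylate | CCOC(=O)/C=C\[Sn](CCCC)(CCCC)CCCC | starting material
23 | hydroxy dienoate from the Stille coupling (not isolated) | COC(=O)[C@H]1O[C@@]12[C@](C)(C(=O)c1ccoc1)CC[C@H]([C@@H](C)O)[C@@]2(C)C(=O)/C=C(\C=C/C(=O)OCC)C(C)(C)O | intermediate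
24 | CNP0293135.1 | COC(=O)[C@H]1O[C@@]12[C@](C)(C(=O)c1ccoc1)CC[C@H]([C@@H](C)O)[C@@]2(C)C(=O)/C=C1\C=CC(=O)OC1(C)C | target

## Step count and risks

Total step count: 13. Longest linear sequence: 12 steps (steps 1 and 3–13 from (S)-carvone; step 2 is a one-step side branch).

Three steps most likely to fail:

Step 6 (the proposed new electrochemical step). The second reduction may stop at the β-hydroxy chloro lactone, or the conjugated lactone may be over-reduced. The fallback uses known chemistry, an intramolecular Horner–Wadsworth–Emmons olefination; it sets out from 7 and comes back at 15. Compound 7 is taken through the reduction/aldol of step 5, but the dialkoxide is quenched with (diethoxyphosphoryl)acetyl chloride to give the bis(phosphonoacetate) ketone F1. LiCl/DBU in MeCN (Masamune–Roush conditions) then closes the ring onto the C1 ketone to give the unsaturated lactone C5-phosphonoacetate F2. The LiOH/MeI treatment of step 7, which also hydrolyses the spectator phosphonoacetate, delivers 15.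

Step 9 (ketone-relayed epoxidation). Hydroxide or hydroperoxide may instead cleave the hindered furoyl ketone (vinylogous retro-Claisen) or the methyl ester. The fallback epoxidises before the furyl carbinol is a ketone; it sets out from 13 and comes back at 18. Treating 13 with t-BuOOH/DBU in THF gives the epoxy lactone F3, with the ester carbon locked cis to C2 by the ring and oxygen entering opposite the C2 methyl and the C6 side chain. LiOH then MeI gives the epoxy hydroxy ester F4, and MnO2 oxidises its furyl carbinol to give 18.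

Step 5 (one-pot reduction/aldol/acylation). The crowded aldolate may revert, or facial selectivity at C2 may be low. The fallback replaces the metal-enolate aldol by an irreversible Lewis-acid aldol through an open transition state; it sets out from 7 and comes back at 11. L-Selectride followed by Me3SiCl/Et3N gives the bis-silyl compound (C1–C2 trimethylsilyl enol ether and C5-carbinol TMS ether) F5. A BF3·OEt2-mediated Mukaiyama aldol with 8 (CH2Cl2, −78 °C; citric acid/MeOH work-up) gives the keto diol F6, which is acylated separately with dichloroacetic anhydride/pyridine/DMAP to 11.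

Further compounds
F1 | step 6 | bis(phosphonoacetate) ketone | O=C1[C@](C)(C(OC(=O)CP(=O)(OCC)OCC)c2ccoc2)CC[C@H]([C@@H](C)OC(=O)CP(=O)(OCC)OCC)[C@@]1(C)C(O[Si](CC)(CC)CC)C#CC(C)(C)O[Si](C)(C)C
F2 | step 6 | unsaturated δ-lactone C5-phosphonoacetate | O=C1OC(c2ccoc2)[C@]3(C)CC[C@H]([C@@H](C)OC(=O)CP(=O)(OCC)OCC)[C@@](C)(C(O[Si](CC)(CC)CC)C#CC(C)(C)O[Si](C)(C)C)C3=C1
F3 | step 9 | epoxy δ-lactone C5-acetate | O=C3[C@H]1O[C@@]12[C@](C)(C(O3)c4ccoc4)CC[C@H]([C@@H](C)OC(C)=O)[C@@]2(C)C(O[Si](CC)(CC)CC)C#CC(C)(C)O[Si](C)(C)C
F4 | step 9 | epoxy hydroxy methyl ester | COC(=O)[C@H]1O[C@@]12[C@](C)(C(O)c1ccoc1)CC[C@H]([C@@H](C)O)[C@@]2(C)C(O[Si](CC)(CC)CC)C#CC(C)(C)O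
F5 | step 5 | bis-silyl compound (TMS enol ether and C5-carbinol TMS ether) | C[Si](C)(C)OC1=C(C)CC[C@H]([C@@H](C)O[Si](C)(C)C)[C@@]1(C)C(O[Si](CC)(CC)CC)C#CC(C)(C)O[Si](C)(C)C
F6 | step 5 | keto diol | O=C1[C@](C)(C(O)c2ccoc2)CC[C@H]([C@@H](C)O)[C@@]1(C)C(O[Si](CC)(CC)CC)C#CC(C)(C)O[Si](C)(C)C
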